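In germacrane numbering (ketone C2, lactone oxygen on C6, ester on C8) the ten-membered ring holds the 1,5-diene C10=C1–C2(=O)–C3–C4=C5, and its central bond C2–C3 is read as the σ bond made in a Cope shift. The key step therefore expands an easily built, stereodefined cyclohexane (ring atoms C5–C10, already carrying the butenolide) in which C10 bears methyl and a ketene arm (C1=C2=O) trans to the isopropenyl group on C5. The ketene-Cope rearrangement forms C2–C3, cleaves C5–C10 and sets the ring, the enone and both E-alkenes at once. The precursor is an elemane-type acid made by an enantioselective Diels–Alder reaction.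

Key step: step 13

Remark: atom labels C1–C15 in the text follow germacrane numbering (C14 = methyl on C10, C15 = methyl on C4, C11–C13 = lactone carbons).
Assumption: the (S)-diphenylprolinol-derived oxazaborolidinium catalyst is taken to give the (1R,6R) adduct 4; if the facial sense is the opposite, its enantiomer is used and nothing else changes.

Step 1
Reactants: 1 but-3-en-2-one (methyl vinyl ketone)
Product: 2 2-(triisopropylsilyloxy)buta-1,3-diene
Conditions: iPr3SiOTf, Et3N, Et2O, 0 °C → rt
Reagents that add atoms: triisopropylsilyl trifluoromethanesulfonate, CC(C)[Si](C(C)C)(C(C)C)OS(=O)(=O)C(F)(F)F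
Why: amine-mediated O-silylation of the enone (silyl enol ether formation) should give the 2-silyloxydiene; no stereocentre is formed.

Step 2
Reactants: 2 2-(triisopropylsilyloxy)buta-1,3-diene; 3 ethyl (2E)-3-methyl-4-oxobut-2-enoate
Product: 4 ethyl (1R,6R)-6-formyl-6-methyl-3-[(triisopropylsilyl)oxy]cyclohex-3-ene-1-carboxylate (formyl trans to ester)
Conditions: oxazaborolidinium triflimide from (S)-α,α-diphenylprolinol and o-tolylboronic acid, activated with HNTf2 (20 mol %), CH2Cl2, −78 → −40 °C
Reagents that add atoms: none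
Why: catalytic enantioselective Diels–Alder reaction; the boron-bound formyl group directs the CH2 terminus next to the silyloxy carbon onto the ester-bearing β-carbon (silyloxy carbon "para" to the new quaternary carbon), the E geometry of 3 is transferred suprafacially so that formyl and ester end up trans, and the catalyst shields one face of the enal and so sets both centres absolutely.

Step 3
Reactants: 4 ethyl (1R,6R)-6-formyl-6-methyl-3-[(triisopropylsilyl)oxy]cyclohex-3-ene-1-carboxylate
Product: 6 ethyl (1R,6R)-6-ethynyl-6-methyl-3-[(triisopropylsilyl)oxy]cyclohex-3-ene-1-carboxylate, via diazoalkene 5 (not isolated)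
Conditions: Me3SiCHN2, nBuLi, THF, −78 °C → rt
Reagents that add atoms: (trimethylsilyl)diazomethane, C[Si](C)(C)C=[N+]=[N-]
Why: Colvin rearrangement (addition of the lithiated silyldiazomethane, Peterson-type loss of silanolate, loss of N2 and 1,2-hydride shift of the alkylidene carbene) should turn the non-enolisable aldehyde into the terminal alkyne, a robust latent form of the C1–C2 arm; the ester is not attacked at −78 °C and no stereocentre is touched.

Step 4
Reactants: 6 ethyl (1R,6R)-6-ethynyl-6-methyl-3-[(triisopropylsilyl)oxy]cyclohex-3-ene-1-carboxylate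
Product: 7 2-{(1R,6R)-6-ethynyl-6-methyl-3-[(triisopropylsilyl)oxy]cyclohex-3-en-1-yl}propan-2-ol
Conditions: MeMgBr (5 equiv), CeCl3, THF, −78 → 0 °C; aq. NH4Cl
Reagents that add atoms: methylmagnesium bromide, C[Mg]Br
Why: double Grignard addition to the ester, with CeCl3 suppressing enolisation and hence epimerisation at the ester-bearing carbon; the alkyne C–H only consumes one equivalent of reagent.

Step 5
Reactants: 7 2-{(1R,6R)-6-ethynyl-6-methyl-3-[(triisopropylsilyl)oxy]cyclohex-3-en-1-yl}propan-2-ol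
Product: 8 {[(4R,5S)-4-ethynyl-4-methyl-5-(prop-1-en-2-yl)cyclohex-1-en-1-yl]oxy}triisopropylsilane (ethynyl trans to isopropenyl)
Conditions: methyl N-(triethylammoniosulfonyl)carbamate (Burgess reagent), PhMe, 60 °C
Reagents that add atoms: none
Why: Burgess dehydration by syn-elimination; loss of a methyl hydrogen is favoured statistically and because the alternative tetrasubstituted exocyclic alkene would suffer allylic strain against the neighbouring quaternary carbon, so the isopropenyl group should form.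

Step 6
Reactants: 8 {[(4R,5S)-4-ethynyl-4-methyl-5-(prop-1-en-2-yl)cyclohex-1-en-1-yl]oxy}triisopropylsilane
Product: 10 (2S,4R,5S)-4-ethynyl-4-methyl-5-(prop-1-en-2-yl)-2-[(triisopropylsilyl)oxy]cyclohexan-1-one, via silyloxy epoxide 9 (not isolated)
Conditions: mCPBA (1.05 equiv), NaHCO3, CH2Cl2, −20 °C
Reagents that add atoms: meta-chloroperoxybenzoic acid, OOC(=O)c1cccc(Cl)c1
Why: Rubottom oxidation; the electron-rich silyl enol ether is epoxidised far faster than the isopropenyl group, from the face anti to the pseudoaxial C-methyl group (or, in the other half-chair, anti to the pseudoaxial isopropenyl group), i.e. cis to ethynyl, and the epoxide opens with 1,4-silyl shift to the α-silyloxy ketone; this centre stays epimerisable and the wanted equatorial isomer is also the thermodynamic one once the second oxygen is in place.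

Step 7
Reactants: 10 (2S,4R,5S)-4-ethynyl-4-methyl-5-(prop-1-en-2-yl)-2-[(triisopropylsilyl)oxy]cyclohexan-1-one
Product: 12 (2R,3S,4R,6S)-4-ethynyl-2-hydroxy-4-methyl-3-(prop-1-en-2-yl)-6-[(triisopropylsilyl)oxy]cyclohexan-1-one, via sodium enolate 11 (not isolated)
Conditions: NaN(SiMe3)2, THF, −78 °C; then 2-(phenylsulfonyl)-3-phenyloxaziridine; aq. NH4Cl
Reagents that add atoms: 2-(phenylsulfonyl)-3-phenyloxaziridine, O=S(=O)(N1OC1c1ccccc1)c1ccccc1
Why: kinetic enolisation toward the methylene (not the silyloxy-bearing methine) and Davis hydroxylation of the enolate anti to the adjacent isopropenyl group should give the trans (equatorial) alcohol, cis to the silyloxy group across the ketone.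

Step 8
Reactants: 13 (diethoxyphosphoryl)acetic acid; 14 (chloromethoxy)triisopropylsilane
Product: 16 2-(diethoxyphosphoryl)-3-[(triisopropylsilyl)oxy]propanoic acid (racemic), via dilithio dianion 15 (not isolated)
Conditions: LiN(iPr)2 (2.1 equiv), THF, −78 °C; then 14, −78 → 0 °C; aq. citric acid
Reagents that add atoms: none
Why: C-alkylation of the carboxylate/phosphonate dianion by the reactive chloromethyl silyl ether (dianion alkylation) installs the protected C13 oxygen on the future C11.

Step 9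
Reactants: 12 (2R,3S,4R,6S)-4-ethynyl-2-hydroxy-4-methyl-3-(prop-1-en-2-yl)-6-[(triisopropylsilyl)oxy]cyclohexan-1-one; 16 2-(diethoxyphosphoryl)-3-[(triisopropylsilyl)oxy]propanoic acid
Product: 17 (1R,2S,3R,5S)-3-ethynyl-3-methyl-6-oxo-2-(prop-1-en-2-yl)-5-[(triisopropylsilyl)oxy]cyclohexyl 2-(diethoxyphosphoryl)-3-[(triisopropylsilyl)oxy]propanoate (epimers at the phosphonate carbon)
Conditions: EDC·HCl, DMAP, CH2Cl2, 0 °C → rt
Reagents that add atoms: none
Why: carbodiimide/DMAP (Steglich) esterification of the secondary α-hydroxy ketone; the phosphonate-carbon epimers converge in the next step.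

Step 10
Reactants: 17 the phosphonate ester of step 9
Product: 18 (4S,6R,7S,7aR)-6-ethynyl-6-methyl-7-(prop-1-en-2-yl)-4-[(triisopropylsilyl)oxy]-3-{[(triisopropylsilyl)oxy]methyl}-5,6,7,7a-tetrahydro-1-benzofuran-2(4H)-one
Conditions: LiCl, iPr2NEt, MeCN, rt
Reagents that add atoms: none
Why: intramolecular Horner–Wadsworth–Emmons olefination under Masamune–Roush conditions closes the butenolide onto the activated α,α'-dioxygenated ketone; silanolate is a poor leaving group, so closure should outrun β-elimination, and the two centres flanking the ketone stay in (or equilibrate to) the all-equatorial, cis arrangement.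

Step 11
Reactants: 18 the ethynyl butenolide of step 10
Product: 20 2-[(4S,6S,7S,7aR)-6-methyl-2-oxo-7-(prop-1-en-2-yl)-4-[(triisopropylsilyl)oxy]-3-{[(triisopropylsilyl)oxy]methyl}-2,4,5,6,7,7a-hexahydro-1-benzofuran-6-yl]acetaldehyde, via alkenylborane 19 (not isolated)
Conditions: (c-C6H11)2BH (from BH3·SMe2 and cyclohexene), THF, 0 °C; then H2O2, pH 7 phosphate buffer, 0 °C → rt
Reagents that add atoms: hydrogen peroxide, OO
Why: anti-Markovnikov hydroboration of the terminal alkyne by the bulky dialkylborane is much faster than attack on the hindered 1,1-disubstituted alkene or the tetrasubstituted butenolide, and buffered oxidation of the alkenylborane should give the aldehyde via its enol.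

Step 12
Reactants: 20 the aldehyde of step 11
Product: 21 2-[(4S,6S,7S,7aR)-6-methyl-2-oxo-7-(prop-1-en-2-yl)-4-[(triisopropylsilyl)oxy]-3-{[(triisopropylsilyl)oxy]methyl}-2,4,5,6,7,7a-hexahydro-1-benzofuran-6-yl]acetic acid
Conditions: NaClO2, NaH2PO4, 2-methylbut-2-ene, tBuOH/H2O, 0 °C → rt
Reagents that add atoms: sodium chlorite, [Na+].[O-]Cl=O
Why: Pinnick oxidation; chlorite oxidises only the aldehyde and the alkene scavenger protects the isopropenyl group from hypochlorous acid.

Step 13
Reactants: 21 the elemane-type acetic acid of step 12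
Product: 24 (6R,8S)-2-oxo-8,13-bis[(triisopropylsilyl)oxy]germacra-1(10)E,4E,7(11)-trien-12,6-olide, via acid chloride 22 (not isolated), via ketene 23 (not isolated)
Conditions: 1-chloro-N,N,2-trimethylprop-1-en-1-amine, CH2Cl2, 0 °C → rt; then slow addition to Et3N (3 equiv), PhMe (final 0.005 M), 80 °C
Reagents that add atoms: none
Why: Proposed new method: the amine dehydrohalogenates acid chloride 22 to aldoketene 23, whose ketene carbon C2 and the CH2 terminus C3 of the isopropenyl group are the ends of the 1,5-diene O=C2=C1–C10–C5–C4=C3, so a [3,3]-sigmatropic (Cope) shift forms C2–C3, cleaves the ring bond C5–C10 and gives the cross-conjugated enone directly; the closest known reaction types are the tandem Wolff/Cope rearrangement of 2-vinylcyclopropyl ketenes and, for this ring system, the thermal elemane–germacrane Cope equilibrium. The ten-membered ring is closed by sigmatropic ring expansion of the cyclohexane (six to ten atoms) through a chair-like six-centre transition state, not by an exo or endo cyclisation. No stereocentre is created: C5 and C10 are sacrificed, C6 and C8 are untouched, and the trans-diequatorial placement of the ketene and isopropenyl arms in the chair array should fix both trisubstituted alkenes as E. Unlike the hydrocarbon equilibrium, the step should be irreversible, because a ketene π bond is exchanged for a conjugated enone carbonyl, which outweighs the strain of the medium ring. The selectivity needed is Cope shift over ketene dimerisation and over ene or [2+2] closure onto the isopropenyl group; high dilution, the polarity match (nucleophilic 1,1-disubstituted alkene terminus onto the ketene carbonyl carbon) and the antiperiplanar alignment of the C5–C10 bond with both π systems should secure it.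

Step 14
Reactants: 24 (6R,8S)-2-oxo-8,13-bis[(triisopropylsilyl)oxy]germacra-1(10)E,4E,7(11)-trien-12,6-olide
Product: 25 (6R,8S)-8,13-dihydroxy-2-oxogermacra-1(10)E,4E,7(11)-trien-12,6-olide
Conditions: HF·pyridine, pyridine, THF, 0 °C → rt
Reagents that add atoms: none
Why: fluoride-mediated cleavage of both silyl ethers under buffered conditions that the enone-deactivated 1(10),4-diene and the butenolide should tolerate.

Step 15
Reactants: 25 (6R,8S)-8,13-dihydroxy-2-oxogermacra-1(10)E,4E,7(11)-trien-12,6-olide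
Product: 26 (6R,8S)-13-acetoxy-8-hydroxy-2-oxogermacra-1(10)E,4E,7(11)-trien-12,6-olide
Conditions: AcCl (1.05 equiv), 2,4,6-collidine, CH2Cl2, −78 °C
Reagents that add atoms: acetyl chloride, CC(=O)Cl
Why: chemoselective acylation of the primary allylic alcohol over the hindered secondary one with acetyl chloride and collidine at low temperature.

Step 16
Reactants: 26 (6R,8S)-13-acetoxy-8-hydroxy-2-oxogermacra-1(10)E,4E,7(11)-trien-12,6-olide
Product: 27 CNP0325594.1, (6R,8S)-13-acetoxy-8-(methacryloyloxy)-2-oxogermacra-1(10)E,4E,7(11)-trien-12,6-olide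
Conditions: methacrylic anhydride, DMAP (cat.), Et3N, CH2Cl2, 0 °C → rt
Reagents that add atoms: methacrylic anhydride, C=C(C)C(=O)OC(=O)C(C)=C
Why: DMAP-catalysed acylation of the remaining secondary alcohol (retention at C8) should be fast enough at 0 °C to precede any migration of the lactone to O8, and completes the target.

Compound list
1 | but-3-en-2-one | CC(=O)C=C | starting material
2 | 2-(triisopropylsilyloxy)buta-1,3-diene | C=CC(=C)O[Si](C(C)C)(C(C)C)C(C)C | intermediate
3 | ethyl (2E)-3-methyl-4-oxobut-2-enoate | CCOC(=O)/C=C(\C)C=O | starting material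
4 | ethyl (1R,6R)-6-formyl-6-methyl-3-[(triisopropylsilyl)oxy]cyclohex-3-ene-1-carboxylate | CCOC(=O)[C@@H]1CC(O[Si](C(C)C)(C(C)C)C(C)C)=CC[C@@]1(C)C=O | intermediate
5 | diazoalkene from 4 (CH=C=N2 in place of CHO; not isolated) | CCOC(=O)[C@@H]1CC(O[Si](C(C)C)(C(C)C)C(C)C)=CC[C@@]1(C)C=C=[N+]=[N-] | intermediate
6 | ethyl (1R,6R)-6-ethynyl-6-methyl-3-[(triisopropylsilyl)oxy]cyclohex-3-ene-1-carboxylate | CCOC(=O)[C@@H]1CC(O[Si](C(C)C)(C(C)C)C(C)C)=CC[C@@]1(C)C#C | intermediate
7 | 2-{(1R,6R)-6-ethynyl-6-methyl-3-[(triisopropylsilyl)oxy]cyclohex-3-en-1-yl}propan-2-ol | CC(C)(O)[C@@H]1CC(O[Si](C(C)C)(C(C)C)C(C)C)=CC[C@@]1(C)C#C | intermediate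
8 | {[(4R,5S)-4-ethynyl-4-methyl-5-(prop-1-en-2-yl)cyclohex-1-en-1-yl]oxy}triisopropylsilane | C=C(C)[C@@H]1CC(O[Si](C(C)C)(C(C)C)C(C)C)=CC[C@@]1(C)C#C | intermediate
9 | silyloxy epoxide of 8 (oxirane oxygen cis to ethynyl; not isolated) | C=C(C)[C@@H]1C[C@@]2(O[Si](C(C)C)(C(C)C)C(C)C)O[C@H]2C[C@@]1(C)C#C | intermediate
10 | (2S,4R,5S)-4-ethynyl-4-methyl-5-(prop-1-en-2-yl)-2-[(triisopropylsilyl)oxy]cyclohexan-1-one | C=C(C)[C@@H]1CC(=O)[C@@H](O[Si](C(C)C)(C(C)C)C(C)C)C[C@@]1(C)C#C | intermediate
11 | sodium enolate of 10 toward the methylene carbon (not isolated) | C=C(C)[C@@H]1C=C([O-])[C@@H](O[Si](C(C)C)(C(C)C)C(C)C)C[C@@]1(C)C#C.[Na+] | intermediate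
12 | (2R,3S,4R,6S)-4-ethynyl-2-hydroxy-4-methyl-3-(prop-1-en-2-yl)-6-[(triisopropylsilyl)oxy]cyclohexan-1-one | C=C(C)[C@@H]1[C@@H](O)C(=O)[C@@H](O[Si](C(C)C)(C(C)C)C(C)C)C[C@@]1(C)C#C | intermediate
13 | (diethoxyphosphoryl)acetic acid | CCOP(=O)(CC(=O)O)OCC | starting material
14 | (chloromethoxy)triisopropylsilane | ClCO[Si](C(C)C)(C(C)C)C(C)C | starting material
15 | dilithio dianion of 13 (not isolated) | [Li+].[Li+].CCOP(=O)(OCC)[CH-]C(=O)[O-] | intermediate
16 | 2-(diethoxyphosphoryl)-3-[(triisopropylsilyl)oxy]propanoic acid (racemic) | CCOP(=O)(OCC)C(CO[Si](C(C)C)(C(C)C)C(C)C)C(=O)O | intermediate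
17 | (1R,2S,3R,5S)-3-ethynyl-3-methyl-6-oxo-2-(prop-1-en-2-yl)-5-[(triisopropylsilyl)oxy]cyclohexyl 2-(diethoxyphosphoryl)-3-[(triisopropylsilyl)oxy]propanoate | C=C(C)[C@@H]1[C@@H](OC(=O)C(CO[Si](C(C)C)(C(C)C)C(C)C)P(=O)(OCC)OCC)C(=O)[C@@H](O[Si](C(C)C)(C(C)C)C(C)C)C[C@@]1(C)C#C | intermediate
18 | (4S,6R,7S,7aR)-6-ethynyl-6-methyl-7-(prop-1-en-2-yl)-4-[(triisopropylsilyl)oxy]-3-{[(triisopropylsilyl)oxy]methyl}-5,6,7,7a-tetrahydro-1-benzofuran-2(4H)-one | C=C(C)[C@@H]1[C@H]2OC(=O)C(CO[Si](C(C)C)(C(C)C)C(C)C)=C2[C@@H](O[Si](C(C)C)(C(C)C)C(C)C)C[C@@]1(C)C#C | intermediate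
19 | (E)-alkenyl(dicyclohexyl)borane from 18 (not isolated) | C=C(C)[C@@H]1[C@H]2OC(=O)C(CO[Si](C(C)C)(C(C)C)C(C)C)=C2[C@@H](O[Si](C(C)C)(C(C)C)C(C)C)C[C@@]1(C)/C=C/B(C1CCCCC1)C1CCCCC1 | intermediate
20 | 2-[(4S,6S,7S,7aR)-6-methyl-2-oxo-7-(prop-1-en-2-yl)-4-[(triisopropylsilyl)oxy]-3-{[(triisopropylsilyl)oxy]methyl}-2,4,5,6,7,7a-hexahydro-1-benzofuran-6-yl]acetaldehyde | C=C(C)[C@@H]1[C@H]2OC(=O)C(CO[Si](C(C)C)(C(C)C)C(C)C)=C2[C@@H](O[Si](C(C)C)(C(C)C)C(C)C)C[C@@]1(C)CC=O | intermediate
21 | 2-[(4S,6S,7S,7aR)-6-methyl-2-oxo-7-(prop-1-en-2-yl)-4-[(triisopropylsilyl)oxy]-3-{[(triisopropylsilyl)oxy]methyl}-2,4,5,6,7,7a-hexahydro-1-benzofuran-6-yl]acetic acid | C=C(C)[C@@H]1[C@H]2OC(=O)C(CO[Si](C(C)C)(C(C)C)C(C)C)=C2[C@@H](O[Si](C(C)C)(C(C)C)C(C)C)C[C@@]1(C)CC(=O)O | intermediate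
22 | acid chloride of 21 (not isolated) | C=C(C)[C@@H]1[C@H]2OC(=O)C(CO[Si](C(C)C)(C(C)C)C(C)C)=C2[C@@H](O[Si](C(C)C)(C(C)C)C(C)C)C[C@@]1(C)CC(=O)Cl | intermediate
23 | ketene from 22 (C10–CH=C=O; not isolated) | C=C(C)[C@@H]1[C@H]2OC(=O)C(CO[Si](C(C)C)(C(C)C)C(C)C)=C2[C@@H](O[Si](C(C)C)(C(C)C)C(C)C)C[C@@]1(C)C=C=O | intermediate
24 | (6R,8S)-2-oxo-8,13-bis[(triisopropylsilyl)oxy]germacra-1(10)E,4E,7(11)-trien-12,6-olide | CC(C)[Si](C(C)C)(C(C)C)O[C@H]1C/C(C)=C/C(=O)C/C(C)=C/[C@H]2OC(=O)C(CO[Si](C(C)C)(C(C)C)C(C)C)=C12 | intermediate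
25 | (6R,8S)-8,13-dihydroxy-2-oxogermacra-1(10)E,4E,7(11)-trien-12,6-olide | O[C@H]1C/C(C)=C/C(=O)C/C(C)=C/[C@H]2OC(=O)C(CO)=C12 | intermediate
26 | (6R,8S)-13-acetoxy-8-hydroxy-2-oxogermacra-1(10)E,4E,7(11)-trien-12,6-olide | O[C@H]1C/C(C)=C/C(=O)C/C(C)=C/[C@H]2OC(=O)C(COC(C)=O)=C12 | intermediate
27 | CNP0325594.1, (6R,8S)-13-acetoxy-8-(methacryloyloxy)-2-oxogermacra-1(10)E,4E,7(11)-trien-12,6-olide | C=C(C)C(=O)O[C@H]1C/C(C)=C/C(=O)C/C(C)=C/[C@H]2OC(=O)C(COC(C)=O)=C12 | target

Total step count: 16. Longest linear sequence: 15 steps (steps 1–7 and 9–16; step 8 is a one-step side branch).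

Steps most likely to fail

1. Step 13 (new method). The aldoketene may dimerise, or close onto the isopropenyl group by an ene or [2+2] pathway, instead of undergoing the sigmatropic shift; the amine may also move the β,γ-double bond of the product into conjugation. The fallback runs the ring expansion at the alcohol oxidation level with known chemistry and sets out from aldehyde 20. TESOTf/Et3N (CH2Cl2, −78 °C) should give the triethylsilyl enol ether of 20 F1. Heating (o-dichlorobenzene, 180–200 °C, sealed tube) establishes the known elemane–germacrane Cope equilibrium, which still forms C2–C3 and is expected to lie on the side of F1. The 2-(triethylsilyloxy)germacranolide F2 is separated and unchanged F1 is resubjected. PPTS/MeOH (0 °C) removes the allylic triethylsilyl group selectively to give the C2 allylic alcohol F3, and Dess–Martin oxidation (NaHCO3, CH2Cl2) returns to the route at 24.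

2. Step 10. The phosphonate carbanion may lose silanolate by E1cB elimination faster than it closes onto the hindered ketone. The fallback turns that elimination into the productive pathway and sets out from 12. Esterification (EDC·HCl, DMAP) with 2-(diethoxyphosphoryl)acrylic acid, C=C(C(=O)O)P(=O)(OCC)OCC, should give the phosphonoacrylate ester of 12 F4. Sodium 4-methoxybenzyl oxide (4-methoxybenzyl alcohol, NaH, THF, 0 °C) adds to the vinylphosphonate and the resulting carbanion closes by intramolecular Horner–Wadsworth–Emmons olefination (tandem oxa-Michael/olefination) to the C13 4-methoxybenzyl ether butenolide F5. DDQ (CH2Cl2, pH 7 buffer) releases the C13 primary alcohol F6, and iPr3SiOTf/2,6-lutidine returns to the route at 18.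

3. Step 5. Elimination toward the ring methine would give the tetrasubstituted isopropylidene isomer and destroy the Cope terminus. The fallback builds the alkene by olefination and sets out from ester 6. Me(MeO)NH·HCl/iPrMgCl (THF, −20 °C) should give the Weinreb amide of 6 F7. MeMgBr (THF, 0 °C) gives the methyl ketone F8, and Ph3P=CH2 (from Ph3PCH3Br and KOtBu, THF, 0 °C) methylenates it regiospecifically, returning to the route at 8.

Further compounds
F1 | step 13 | triethylsilyl enol ether of 20 (E/Z mixture) | C=C(C)[C@@H]1[C@H]2OC(=O)C(CO[Si](C(C)C)(C(C)C)C(C)C)=C2[C@@H](O[Si](C(C)C)(C(C)C)C(C)C)C[C@@]1(C)C=CO[Si](CC)(CC)CC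
F2 | step 13 | (6R,8S)-2-(triethylsilyloxy)-8,13-bis[(triisopropylsilyl)oxy]germacra-1(10)E,4E,7(11)-trien-12,6-olide (C2 epimers) | CC(C)[Si](C(C)C)(C(C)C)O[C@H]1C/C(C)=C/C(O[Si](CC)(CC)CC)C/C(C)=C/[C@H]2OC(=O)C(CO[Si](C(C)C)(C(C)C)C(C)C)=C12
F3 | step 13 | (6R,8S)-2-hydroxy-8,13-bis[(triisopropylsilyl)oxy]germacra-1(10)E,4E,7(11)-trien-12,6-olide (C2 epimers) | CC(C)[Si](C(C)C)(C(C)C)O[C@H]1C/C(C)=C/C(O)C/C(C)=C/[C@H]2OC(=O)C(CO[Si](C(C)C)(C(C)C)C(C)C)=C12
F4 | step 10 | 2-(diethoxyphosphoryl)acrylate ester of 12 | C=C(C)[C@@H]1[C@@H](OC(=O)C(=C)P(=O)(OCC)OCC)C(=O)[C@@H](O[Si](C(C)C)(C(C)C)C(C)C)C[C@@]1(C)C#C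
F5 | step 10 | analogue of 18 with a 4-methoxybenzyl ether on C13 | C=C(C)[C@@H]1[C@H]2OC(=O)C(COCc3ccc(OC)cc3)=C2[C@@H](O[Si](C(C)C)(C(C)C)C(C)C)C[C@@]1(C)C#C
F6 | step 10 | analogue of 18 with free C13 hydroxyl | C=C(C)[C@@H]1[C@H]2OC(=O)C(CO)=C2[C@@H](O[Si](C(C)C)(C(C)C)C(C)C)C[C@@]1(C)C#C
F7 | step 5 | (1R,6R)-6-ethynyl-N-methoxy-N,6-dimethyl-3-[(triisopropylsilyl)oxy]cyclohex-3-ene-1-carboxamide | CON(C)C(=O)[C@@H]1CC(O[Si](C(C)C)(C(C)C)C(C)C)=CC[C@@]1(C)C#C
F8 | step 5 | 1-{(1R,6R)-6-ethynyl-6-methyl-3-[(triisopropylsilyl)oxy]cyclohex-3-en-1-yl}ethan-1-one | CC(=O)[C@@H]1CC(O[Si](C(C)C)(C(C)C)C(C)C)=CC[C@@]1(C)C#C
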